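Numbering: C1 (quaternary, methyl), C2, C3, C4 (isopropyl carbinol), C5 (fusion CH), C6 (ester carbinol), C7, C8(Me)=C9, C10; ring A is the cyclopentane C1–C5, ring B the cycloheptene. Ring B is disconnected at C9–C10 and C6–C7. Since C10, C1, C5 and C6 can be held on ring A as an s-cis-locked 1-silyloxydiene, with C10 the terpinen-4-ol methyl, a gold acetoxyvinylcarbenoid from prop-2-ynyl acetate supplies C7–C8–C9 in one operation: cyclopropanation of C1=C10, then Cope shift, closing ring B and leaving a C8 enol acetate and a C1=C5 olefin as handles for the two methyl groups. The precursor is the exocyclic silyl dienol ether of a cyclopentene carbaldehyde made from (S)-terpinen-4-ol.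

Key step: step 5

Remark: commercial (S)-terpinen-4-ol of high enantiomeric purity is assumed; its carbinol carbon becomes C4 and relays to C1, C5 and C6.
Remark: the C6 centre created in the key step is drawn as the epimer expected from annulation on the diene face remote from the C4 silyloxy group; the other epimer would be carried through the same steps and converges at the C6 ketone of step 11.

Step 1
Reactants: 1 (S)-terpinen-4-ol
Product: 2 (S)-terpinen-4-ol trimethylsilyl ether
Conditions: 1-(trimethylsilyl)imidazole, CH2Cl2, rt
Reagents that add atoms: 1-(trimethylsilyl)imidazole, C[Si](C)(C)n1ccnc1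
Why: O-silylation of the hindered tertiary hydroxyl by silyl transfer from the N-silylimidazole masks the C4 oxygen, which would otherwise form a lactol with the ketone and be lost by β-elimination from the aldehyde in the next two steps; the stereocentre is untouched.

Step 2
Reactants: 2 (S)-terpinen-4-ol trimethylsilyl ether
Product: 4 (S)-6-oxo-3-(propan-2-yl)-3-(trimethylsilyloxy)heptanal, via secondary ozonide 3 (not isolated)
Conditions: O3, CH2Cl2, −78 °C; PPh3, −78 °C to rt
Reagents that add atoms: ozone, O=[O+][O-]
Why: Ozonolysis of the only C=C bond (dipolar cycloaddition, cycloreversion and recombination to ozonide 3) followed by reductive cleavage with PPh3 should give the 1,6-keto aldehyde without touching the silyl ether or the quaternary centre.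

Step 3
Reactants: 4 (S)-6-oxo-3-(propan-2-yl)-3-(trimethylsilyloxy)heptanal
Product: 5 (R)-2-methyl-5-(propan-2-yl)-5-(trimethylsilyloxy)cyclopent-1-ene-1-carbaldehyde
Conditions: piperidine, AcOH (cat.), PhMe, rt to 50 °C
Reagents that add atoms: none
Why: Amine-catalysed intramolecular aldol condensation: the aldehyde enamine (nucleophilic at the future C5) attacks the methyl ketone (future C1) in a 5-exo-trig closure and dehydration gives the cyclopentene carbaldehyde, not the acetylcyclopentene that hydroxide would favour; C4 bears no hydrogen and cannot epimerise.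

Step 4
Reactants: 5 (R)-2-methyl-5-(propan-2-yl)-5-(trimethylsilyloxy)cyclopent-1-ene-1-carbaldehyde
Product: 6 exocyclic (Z) silyl dienol ether (C10=C1–C5=C6–OSi(tBu)Me2 on ring A)
Conditions: TBSOTf, Et3N, CH2Cl2, −78 to 0 °C
Reagents that add atoms: tert-butyldimethylsilyl triflate, CC(C)(C)[Si](C)(C)OS(=O)(=O)C(F)(F)F
Why: Soft enolisation to the vinylogous silyl enol ether: O-silylation gives a silyloxyallyl cation and Et3N removes a proton from the freely rotating C10 methyl, not from the ring methylene C2 whose two faces are screened by the C4 substituents, while the silyloxy group settles outside the locked s-cis diene ((Z) geometry, OSi cis to C4).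

Step 5
Reactants: 6 exocyclic (Z) silyl dienol ether; 7 prop-2-ynyl acetate
Product: 9 ring B enol acetate (C8(OAc)=C9 and C1=C5 olefins; 6-OSi(tBu)Me2; 4-OSiMe3), via cis-divinylcyclopropane 8 (not isolated)
Conditions: Ph3PAuNTf2 (5 mol %, monovalent gold), 4 Å MS, CH2Cl2, 0 °C to rt, slow addition of 7
Reagents that add atoms: none
Why: The cationic gold centre activates the alkyne of 7, the acetate shifts 1,2 through a dioxolenium ion, and the resulting acetoxyvinyl gold carbenoid (carbene carbon C9, acetoxy carbon C8, methylene C7) cyclopropanates the terminal C1=C10 bond of 6 (bonds C9–C10 and C1–C9) to give cis-divinylcyclopropane 8, which undergoes the Cope shift at or below room temperature. The closest known reaction type is the gold-catalysed 1,2-acyloxy migration, cyclopropanation and Cope cascade of propargyl esters with 1,3-dienes to cyclohepta-1,4-dienes, a formal (4+3) annulation. Ring B is closed by the boat [3,3] shift that forms C6–C7 as C1–C9 breaks; a stepwise path, attack of C10 on the carbenoid and closure of the allylgold unit on the C6 oxocarbenium ion, would lead to the same ring. The one new stereocentre, C6, follows from the diene face that is engaged, for which the C4 centre gives only a modest bias (the face remote from OSiMe3 is assumed), and it is erased at step 11. Site selectivity for C1=C10 over the C5=C6 enol ether is required and is secured by C10 being the unhindered, vinylogously nucleophilic terminus, whereas C5 is shielded by the quaternary C4. The exocyclic diene is locked s-cis and its (Z) enol ether puts hydrogen, not OSi, on the inside of C6, so the boat is unencumbered, and the silver-free catalyst spares the acid-labile silyl ethers.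

Step 6
Reactants: 9 ring B enol acetate
Product: 11 C8 enol triflate (C8(OTf)=C9), via lithium enolate 10 (not isolated)
Conditions: MeLi (2.2 equiv), THF, −78 to 0 °C; PhNTf2, −78 °C to rt
Reagents that add atoms: N-phenylbis(trifluoromethanesulfonimide), O=S(=O)(N(c1ccccc1)S(=O)(=O)C(F)(F)F)C(F)(F)F
Why: Two equivalents of MeLi cleave the enol acetate to the regiodefined lithium enolate 10, which cannot equilibrate or eliminate the C6 silyloxy group in the absence of a proton source, and O-sulfonylation with PhNTf2 fixes the C8=C9 position as the enol triflate.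

Step 7
Reactants: 11 C8 enol triflate
Product: 12 C8-methyl diene (C8(Me)=C9 and C1=C5; 6-OSi(tBu)Me2; 4-OSiMe3)
Conditions: MeMgBr, Fe(acac)3 (5 mol %, trivalent iron), THF/NMP, −30 to 0 °C
Reagents that add atoms: methylmagnesium bromide, C[Mg]Br
Why: Iron-catalysed Kumada-type cross-coupling of the alkenyl triflate with MeMgBr replaces OTf by methyl without moving the C8=C9 bond, and both silyl ethers are inert to the Grignard reagent at low temperature.

Step 8
Reactants: 12 C8-methyl diene
Product: 13 tertiary allylic alcohol (free C4–OH; 6-OSi(tBu)Me2)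
Conditions: K2CO3, MeOH, rt
Reagents that add atoms: none
Why: Base-catalysed methanolysis removes the trimethylsilyl ether selectively, since the secondary tert-butyldimethylsilyl ether at C6 is stable to K2CO3/MeOH, and frees the C4 hydroxyl needed for direction.

Step 9
Reactants: 13 tertiary allylic alcohol
Product: 14 cyclopropane (CH2 bridging C1 and C5 on the face of the C4 hydroxyl)
Conditions: Et2Zn, CH2I2, CH2Cl2, −10 to 0 °C
Reagents that add atoms: diiodomethane, ICI
Why: Hydroxyl-directed Simmons–Smith cyclopropanation: the zinc alkoxide of the C4 carbinol delivers methylene to the adjacent electron-rich tetrasubstituted C1=C5 bond on the face of that oxygen, faster than the undirected C8=C9 bond reacts, which places the future C1 methyl syn to the C4 hydroxyl.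

Step 10
Reactants: 14 cyclopropane
Product: 15 cyclopropyl diol (free C4–OH and C6–OH)
Conditions: Bu4NF, THF, rt
Reagents that add atoms: none
Why: Fluoride-mediated silyl ether cleavage under basic conditions spares the two acid-sensitive cyclopropylcarbinol units.

Step 11
Reactants: 15 cyclopropyl diol
Product: 16 cyclopropyl ketone (C6=O; C4–OH)
Conditions: Dess–Martin periodinane, NaHCO3, CH2Cl2, 0 °C to rt
Reagents that add atoms: none
Why: Buffered Dess–Martin oxidation converts the secondary C6 carbinol into the ketone and erases the C6 centre, while the tertiary C4 carbinol cannot be oxidised and retro-aldol cleavage is blocked because C5 is a cyclopropane carbon.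

Step 12
Reactants: 16 cyclopropyl ketone
Product: 19 trans-fused conjugated enone (C6=O; C7=C8; C1 methyl; C4–OH), via dilithium enolate 17 (not isolated), via cis-fused ketone 18 (not isolated)
Conditions: Li, NH3(l)/THF, t-BuOH (1 equiv), −78 °C; isoprene, NH4Cl; then DBU, PhMe, 40 °C
Reagents that add atoms: none
Why: Dissolving-metal reduction of the cyclopropyl ketone cleaves the exocyclic C5–CH2 bond (the one aligned with the carbonyl π system and leading to a primary carbanion), so the methylene becomes the C1 methyl on the face fixed in step 9; protonation of enolate 17 is expected on the open face to give cis-fused 18, and DBU then equilibrates C5 through the enol to the trans-fused series, in which C6 is cis to the hydrogen-bonding C4 hydroxyl and trans to the isopropyl group, the ring B olefin moving into conjugation under the same thermodynamic control.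

Step 13
Reactants: 19 trans-fused conjugated enone
Product: 21 trans-fused β,γ-unsaturated ketone (C6=O; C8=C9), via dipotassium dienolate 20 (not isolated)
Conditions: KOtBu (3 equiv), THF, 0 °C; AcOH, −78 °C
Reagents that add atoms: none
Why: Deconjugative protonation: excess KOtBu converts 19 (and any β,γ-isomer present) into the alkoxide/extended dienolate 20 by removal of a γ-proton at C9, a dianion that can neither undergo retro-aldol cleavage nor eliminate, and kinetic protonation at the α-carbon C7 with cold AcOH restores the C8=C9 bond with C5 unchanged, any material protonated at C9 being 19 again.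

Step 14
Reactants: 21 trans-fused β,γ-unsaturated ketone
Product: 22 (3R,3aS,4S,8aR)-6,8a-dimethyl-3-(propan-2-yl)-1,2,3,3a,4,5,8,8a-octahydroazulene-3,4-diol
Conditions: Me4NBH(OAc)3, MeCN/AcOH, −20 °C to rt
Reagents that add atoms: none
Why: Hydroxyl-directed triacetoxyborohydride reduction: the reagent exchanges an acetate for the C4 hydroxyl and delivers hydride through a six-membered chair to the C6 carbonyl face on the side of O4 (possible because O4 and C6 are cis on ring A in the trans-fused ketone), which sets C6 with H6 on the O4 side and anti to H5.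

Step 15
Reactants: 23 p-coumaric acid
Product: 25 (E)-3-[4-(tert-butyldimethylsilyloxy)phenyl]prop-2-enoic acid, via bis-silyl derivative 24 (not isolated)
Conditions: TBSCl, imidazole, DMF, rt; then AcOH, THF/H2O, rt
Reagents that add atoms: tert-butyldimethylsilyl chloride, CC(C)(C)[Si](C)(C)Cl
Why: Silylation of both acidic hydroxyls followed by selective hydrolysis of the labile silyl ester leaves only the phenol protected, so that the acid cannot acylate itself in step 16; the (E) olefin is unaffected.

Step 16
Reactants: 22 daucane diol; 25 (E)-3-[4-(tert-butyldimethylsilyloxy)phenyl]prop-2-enoic acid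
Product: 26 C6 ester (phenol silyl-protected target)
Conditions: DCC, DMAP, CH2Cl2, 0 °C to rt
Reagents that add atoms: none
Why: Steglich esterification: the acylpyridinium formed from the O-acylisourea acylates the secondary C6 hydroxyl, while the tertiary C4 hydroxyl is too hindered to compete; no stereocentre is touched.

Step 17
Reactants: 26 C6 ester
Product: 27 CNP0265426.1
Conditions: Bu4NF, AcOH, THF, 0 °C
Reagents that add atoms: none
Why: Buffered fluoride cleaves the aryl silyl ether, which is far more labile than an alkyl silyl ether, without transesterifying the cinnamate or adding to its olefin.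

Compound list
1 | (S)-terpinen-4-ol, (1S)-4-methyl-1-(propan-2-yl)cyclohex-3-en-1-ol | CC1=CC[C@](O)(C(C)C)CC1 | starting material
2 | (S)-trimethyl{[4-methyl-1-(propan-2-yl)cyclohex-3-en-1-yl]oxy}silane | CC1=CC[C@](O[Si](C)(C)C)(C(C)C)CC1 | intermediate
3 | secondary ozonide (1,2,4-trioxolane) of 2 across the former ring olefin | CC12OOC(O1)C[C@](O[Si](C)(C)C)(C(C)C)CC2 | intermediate
4 | (S)-6-oxo-3-(propan-2-yl)-3-(trimethylsilyloxy)heptanal | CC(=O)CC[C@@](O[Si](C)(C)C)(C(C)C)CC=O | intermediate
5 | (R)-2-methyl-5-(propan-2-yl)-5-(trimethylsilyloxy)cyclopent-1-ene-1-carbaldehyde | CC1=C(C=O)[C@](O[Si](C)(C)C)(C(C)C)CC1 | intermediate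
6 | tert-butyl{(Z)-[(5R)-2-methylidene-5-(propan-2-yl)-5-(trimethylsilyloxy)cyclopentylidene]methoxy}dimethylsilane (OSi cis to the quaternary carbon) | C=C1CC[C@@](O[Si](C)(C)C)(C(C)C)/C1=C\O[Si](C)(C)C(C)(C)C | intermediate
7 | prop-2-ynyl acetate | C#CCOC(C)=O | starting material
8 | cis-divinylcyclopropane: cyclopropane C1–C9–C10 spiro at C1, C9 bearing the 1-acetoxyethenyl group cis to C5 and on the ring A face opposite OSiMe3, (Z) C5=C6 silyl enol ether retained | CC(=O)OC(=C)[C@@H]1C[C@@]12CC[C@@](O[Si](C)(C)C)(C(C)C)/C2=C\O[Si](C)(C)C(C)(C)C | intermediate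
9 | ring B enol acetate, (3R,4S)-4-(tert-butyldimethylsilyloxy)-3-(propan-2-yl)-3-(trimethylsilyloxy)-1,2,3,4,5,8-hexahydroazulen-6-yl acetate | CC(=O)OC1=CCC2=C([C@@H](O[Si](C)(C)C(C)(C)C)C1)[C@](O[Si](C)(C)C)(C(C)C)CC2 | intermediate
10 | lithium C8=C9 enolate from 9 | [Li+].[O-]C1=CCC2=C([C@@H](O[Si](C)(C)C(C)(C)C)C1)[C@](O[Si](C)(C)C)(C(C)C)CC2 | intermediate
11 | C8 enol triflate (C8(OTf)=C9, C1=C5, 6-OSi(tBu)Me2, 4-OSiMe3) | O=S(=O)(OC1=CCC2=C([C@@H](O[Si](C)(C)C(C)(C)C)C1)[C@](O[Si](C)(C)C)(C(C)C)CC2)C(F)(F)F | intermediate
12 | C8-methyl diene (C8(Me)=C9, C1=C5, 6-OSi(tBu)Me2, 4-OSiMe3) | CC1=CCC2=C([C@@H](O[Si](C)(C)C(C)(C)C)C1)[C@](O[Si](C)(C)C)(C(C)C)CC2 | intermediate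
13 | tertiary allylic alcohol (C4–OH free, 6-OSi(tBu)Me2) | CC1=CCC2=C([C@@H](O[Si](C)(C)C(C)(C)C)C1)[C@](O)(C(C)C)CC2 | intermediate
14 | cyclopropane with CH2 bridging C1 and C5 syn to the C4 hydroxyl, 6-OSi(tBu)Me2 | CC1=CC[C@]23C[C@@]2([C@@H](O[Si](C)(C)C(C)(C)C)C1)[C@](O)(C(C)C)CC3 | intermediate
15 | cyclopropyl diol (C4–OH and C6–OH) | CC1=CC[C@]23C[C@@]2([C@@H](O)C1)[C@](O)(C(C)C)CC3 | intermediate
16 | cyclopropyl ketone (C6=O, C4–OH) | CC1=CC[C@]23C[C@@]2(C(=O)C1)[C@](O)(C(C)C)CC3 | intermediate
17 | dilithium salt: C5=C6 enolate and C4 alkoxide, C1 methyl in place | [Li+].[Li+].CC1=CC[C@@]2(C)CC[C@@]([O-])(C(C)C)C2=C([O-])C1 | intermediate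
18 | cis-fused β,γ-unsaturated ketone (H5 syn to the C1 methyl and C4 hydroxyl) | CC1=CC[C@@]2(C)CC[C@@](O)(C(C)C)[C@H]2C(=O)C1 | intermediate
19 | trans-fused conjugated enone (C6=O, C7=C8; H5 anti to the C1 methyl and C4 hydroxyl) | CC1=CC(=O)[C@H]2[C@](O)(C(C)C)CC[C@]2(C)CC1 | intermediate
20 | dipotassium salt: C6=C7–C8=C9 dienolate and C4 alkoxide | [K+].[K+].CC1=CC[C@@]2(C)CC[C@@]([O-])(C(C)C)[C@@H]2C([O-])=C1 | intermediate
21 | trans-fused β,γ-unsaturated ketone (C6=O, C8=C9) | CC1=CC[C@@]2(C)CC[C@@](O)(C(C)C)[C@@H]2C(=O)C1 | intermediate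
22 | (3R,3aS,4S,8aR)-6,8a-dimethyl-3-(propan-2-yl)-1,2,3,3a,4,5,8,8a-octahydroazulene-3,4-diol | CC1=CC[C@@]2(C)CC[C@@](O)(C(C)C)[C@@H]2[C@@H](O)C1 | intermediate
23 | p-coumaric acid | OC(=O)/C=C/c1ccc(O)cc1 | starting material
24 | tert-butyldimethylsilyl (E)-3-[4-(tert-butyldimethylsilyloxy)phenyl]prop-2-enoate | CC(C)(C)[Si](C)(C)OC(=O)/C=C/c1ccc(O[Si](C)(C)C(C)(C)C)cc1 | intermediate
25 | (E)-3-[4-(tert-butyldimethylsilyloxy)phenyl]prop-2-enoic acid | OC(=O)/C=C/c1ccc(O[Si](C)(C)C(C)(C)C)cc1 | intermediate
26 | C6 ester of 22 with 25 (phenol as tert-butyldimethylsilyl ether) | CC1=CC[C@@]2(C)CC[C@@](O)(C(C)C)[C@@H]2[C@@H](OC(=O)/C=C/c2ccc(O[Si](C)(C)C(C)(C)C)cc2)C1 | intermediate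
27 | CNP0265426.1, (3R,3aS,4S,8aR)-3-hydroxy-6,8a-dimethyl-3-(propan-2-yl)-1,2,3,3a,4,5,8,8a-octahydroazulen-4-yl (2E)-3-(4-hydroxyphenyl)prop-2-enoate | CC1=CC[C@@]2(C)CC[C@@](O)(C(C)C)[C@@H]2[C@@H](OC(=O)/C=C/c2ccc(O)cc2)C1 | target

Total step count: 17
Longest linear sequence: 16 steps (steps 1 to 14, then 16 and 17, from (S)-terpinen-4-ol)

Steps most likely to fail

Step 5. The short-lived gold carbenoid may be consumed by self-reaction of the propargyl ester before the diene captures it, the C6 oxocarbenium intermediate may lose silicon before ring closure (open-chain C10-alkylated enal), or trace acid may hydrolyse the dienol ether. In that case the same two bonds would be made stepwise from 6. Rh2(OAc)4 (divalent rhodium) and diazoacetone cyclopropanate the C1=C10 bond to give the spiro acetylcyclopropane F1. LiN(iPr)2 and Me3SiCl convert its methyl ketone into the 2-(trimethylsilyloxy)vinylcyclopropane F2. Warming, with thermal cis/trans equilibration of the cyclopropane if needed, brings about the Cope shift to the C8 trimethylsilyl enol ether F3. MeLi and then PhNTf2 turn F3 into enol triflate 11, where the route is rejoined.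

Step 12. The C5 configuration runs against the steric bias and rests on thermodynamic control; the free β-hydroxy ketone may open by retro-aldol cleavage of C4–C5, or dehydrate, under the amidine base before epimerisation is complete. In that case the kinetic ketone 18 would be carried on protected. 1-(Trimethylsilyl)imidazole gives the tertiary trimethylsilyl ether F4, in which retro-aldol cleavage is impossible. DBU then equilibrates C5 and the olefin to the trans-fused conjugated enone silyl ether F5. Citric acid in MeOH removes the silyl group and returns 19.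

Step 9. Methylene transfer may stall at the hindered tetrasubstituted C1=C5 bond, so that undirected attack on C8=C9 takes over. In that case the angular methyl would be introduced by conjugate addition. From 13, Bu4NF gives the diol F6, and MnO2 oxidises only the allylic C6 carbinol to the ring-fusion enone F7. Me2CuLi (monovalent copper) with Me3SiCl adds methyl to C1 on the face of the C4 alkoxide, anti to the isopropyl group. Hydrolysis of the silyl enol ether on work-up and the DBU treatment of step 12 then lead to 19.

Further compounds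
F1 | step 5 | spiro acetylcyclopropane from 6 (acetyl on C9, cyclopropane C1–C9–C10, mixture of cyclopropane diastereomers) | CC(=O)C1CC12CC[C@@](O[Si](C)(C)C)(C(C)C)/C2=C\O[Si](C)(C)C(C)(C)C
F2 | step 5 | 2-(trimethylsilyloxy)vinylcyclopropane from F1 | C=C(O[Si](C)(C)C)C1CC12CC[C@@](O[Si](C)(C)C)(C(C)C)/C2=C\O[Si](C)(C)C(C)(C)C
F3 | step 5 | C8 trimethylsilyl enol ether corresponding to 9 | C[Si](C)(C)OC1=CCC2=C([C@@H](O[Si](C)(C)C(C)(C)C)C1)[C@](O[Si](C)(C)C)(C(C)C)CC2
F4 | step 12 | trimethylsilyl ether of cis-fused ketone 18 | CC1=CC[C@@]2(C)CC[C@@](O[Si](C)(C)C)(C(C)C)[C@H]2C(=O)C1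
F5 | step 12 | trimethylsilyl ether of conjugated enone 19 | CC1=CC(=O)[C@H]2[C@](O[Si](C)(C)C)(C(C)C)CC[C@]2(C)CC1
F6 | step 9 | diol from 13 (C4–OH and C6–OH, C1=C5 and C8=C9 olefins) | CC1=CCC2=C([C@@H](O)C1)[C@](O)(C(C)C)CC2
F7 | step 9 | ring-fusion enone (C6=O conjugated to C1=C5, C4–OH, C8=C9) | CC1=CCC2=C(C(=O)C1)[C@](O)(C(C)C)CC2
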